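**Retrosynthetic overview**

1. Numbering (guaiane): C1 (olefinic) and C5 (H) are the ring-fusion carbons; the five-membered ring is C1–C5 with CH3 on C4; the seven-membered ring is C1, C5–C10 with the hydroxyisopropyl group on C7, the ester oxygen on C8 and CH3 on olefinic C10. First disconnections: the ferulate C8–O ester bond; the C7–H/C8–O pair as the syn hydration (hydroboration) of a C7=C8 alkene; the C10 methyl as a reduced C10–CO2Me.
2. Key disconnection: C9–C10 and C5–C6 together, a formal [4+3] union of the rhodium vinylcarbenoid from cyclopentenyl diazoacetate 6 (C10, C1, C5 and the finished five-membered ring with C4) with the 2-substituted butadiene 9 (C9, C8, C7, C6 and the side chain). All fifteen skeletal carbons are in place after this step.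
3. Enabling feature: the seven-membered ring holds the tetrasubstituted C1=C10 alkene and, across the single CH2 group C9, the C7–C8 pair that is a hydrated alkene, with the CH2 groups C9 and C6 at the two ends. It is therefore a latent cyclohepta-1,4-diene, the retron of a cis-divinylcyclopropane Cope rearrangement whose cyclopropane is C10–C9–C8.
4. Ring order: the five-membered ring comes from the starting cyclopentenone (C4 set by asymmetric conjugate reduction); the three-membered ring is made and opened in the key step; the seven-membered ring is closed in the key step, which also sets C5; C7 and C8 are set by one hydroboration.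
5. Fragments: 6 from 3-methylcyclopent-2-en-1-one (3 steps); 9 from 2-methylbut-3-yn-2-ol (2 steps); phenol-protected ferulic acid 19 (1 step).

Key step: step 6

Assumption: the sense of induction of (S)-p-Tol-BINAP in step 1 and of Rh2(R-DOSP)4 in step 6 is taken to be the one needed for the configurations drawn; if either proves opposite, the antipodal ligand or catalyst is used and nothing else changes.

**Route**

Step 1
Reactants: 1 3-methylcyclopent-2-en-1-one
Product: 4 (3S)-3-methylcyclopent-1-en-1-yl trifluoromethanesulfonate, via silyl enol ether 2 (not isolated), via lithium enolate 3 (not isolated)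
Conditions: CuCl (5 mol %), NaOt-Bu (5 mol %), (S)-p-Tol-BINAP (5 mol %), Ph2SiH2 (0.55 equiv), toluene, 0 °C; then MeLi (1.1 equiv), THF, −78 → 0 °C; then PhNTf2, −78 °C → rt
Reagents that add atoms: N-phenylbis(trifluoromethanesulfonimide), O=S(=O)(N(c1ccccc1)S(=O)(=O)C(F)(F)F)C(F)(F)F
Why: Ligand-controlled copper hydride conjugate reduction delivers hydride to one face of the enone and so sets the methyl-bearing centre (future C4), the silyl enol ether keeps the enolate regiochemistry, and Si-to-Li exchange followed by O-triflation gives the enol triflate with the double bond next to that centre.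

Step 2
Reactants: 4 (3S)-3-methylcyclopent-1-en-1-yl trifluoromethanesulfonate
Product: 5 methyl 2-[(3S)-3-methylcyclopent-1-en-1-yl]acetate
Conditions: BrZnCH2CO2Me (from methyl bromoacetate and Zn dust, THF), Pd(dba)2 (3 mol %), P(t-Bu)3 (3 mol %), THF, rt
Reagents that add atoms: methyl bromoacetate (used as its zinc reagent), COC(=O)CBr
Why: Negishi coupling of a Reformatsky reagent with an enol triflate (oxidative addition to zerovalent palladium, transmetalation, reductive elimination) forms the C1–C10 bond and leaves the allylic stereocentre untouched.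

Step 3
Reactants: 5 methyl 2-[(3S)-3-methylcyclopent-1-en-1-yl]acetate
Product: 6 methyl 2-diazo-2-[(3S)-3-methylcyclopent-1-en-1-yl]acetate
Conditions: p-ABSA, DBU, MeCN, 0 °C; used at once
Reagents that add atoms: 4-acetamidobenzenesulfonyl azide, CC(=O)Nc1ccc(cc1)S(=O)(=O)N=[N+]=[N-]
Why: Regitz diazo transfer to the doubly activated methylene (allylic and α to the ester) gives the vinyldiazoacetate, which is used at once because vinyl diazo compounds slowly close to pyrazoles.

Step 4
Reactants: 7 2-methylbut-3-yn-2-ol
Product: 8 triethyl[(2-methylbut-3-yn-2-yl)oxy]silane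
Conditions: TESOTf, 2,6-lutidine, CH2Cl2, 0 °C
Reagents that add atoms: triethylsilyl trifluoromethanesulfonate, CC[Si](CC)(CC)OS(=O)(=O)C(F)(F)F
Why: Silylation of the tertiary propargylic alcohol with the silyl triflate masks the O–H bond, which would otherwise undergo O–H insertion with the carbenoid in step 6.

Step 5
Reactants: 8 triethyl[(2-methylbut-3-yn-2-yl)oxy]silane
Product: 9 triethyl[(2-methyl-3-methylidenepent-4-en-2-yl)oxy]silane
Conditions: ethylene (1 atm), second-generation Grubbs catalyst (H2IMes)(PCy3)Cl2Ru=CHPh (5 mol %), toluene, 80 °C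
Reagents that add atoms: ethylene, C=C
Why: Cross enyne metathesis of a terminal alkyne with ethylene converts the triple bond into a 2-substituted buta-1,3-diene, the silyl ether keeping the propargylic oxygen from binding ruthenium.

Step 6
Reactants: 6 methyl 2-diazo-2-[(3S)-3-methylcyclopent-1-en-1-yl]acetate; 9 triethyl[(2-methyl-3-methylidenepent-4-en-2-yl)oxy]silane
Product: 11 methyl (3S,3aS)-3-methyl-5-{2-[(triethylsilyl)oxy]propan-2-yl}-1,2,3,3a,4,7-hexahydroazulene-8-carboxylate, via cis-divinylcyclopropane 10 (not isolated)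
Conditions: Rh2(R-DOSP)4 (dirhodium tetrakis[(R)-N-(4-dodecylbenzenesulfonyl)prolinate], 1 mol %), 9 (3 equiv), hexanes, −40 °C, 6 added over 2 h, → rt; 60 °C, 1 h if 10 persists
Reagents that add atoms: none
Why: The divalent rhodium catalyst turns 6 into a donor/acceptor vinylcarbenoid that cyclopropanates the monosubstituted vinyl group of 9 (bond from the ester-bearing carbon, future C10, to C9), and the cis-divinylcyclopropane 10 then undergoes Cope rearrangement, which forms C5–C6 and breaks the cyclopropane bond, so that strain release drives the second bond formation; this is the tandem cyclopropanation/Cope rearrangement (formal [4+3] cycloaddition of vinylcarbenoids with dienes), known for cyclic vinyldiazoacetates as a route to hydroazulenes. The three-membered ring closes by [2+1] carbenoid addition and the seven-membered ring closes by a concerted [3,3]-sigmatropic shift through the boat transition state that a cis-divinylcyclopropane must adopt, which also leaves the C1=C10 and C7=C8 alkenes exactly where the target and the next steps need them. The one new stereocentre, C5, is fixed by the configuration of 10, which the chiral catalyst sets in the cyclopropanation (face of the carbenoid, with the diene residue cis to the cyclopentenyl group) and the boat Cope transition state relays, the diene terminus arriving on the face of the cyclopentene cis to the C4 methyl group; C4 itself comes from 6. The step needs site selectivity between the two alkenes of 9, which is secured by the quaternary, inductively deactivating silyloxy-isopropyl group on the 1,1-disubstituted alkene and by the preference of these bulky carbenoids for unhindered vinyl groups; it needs the cis cyclopropane geometry, which is intrinsic to donor/acceptor carbenoids; and it needs catalyst control over the resident C4 centre, for which catalyst-controlled diastereoselective [4+3] reactions of chiral partners are the precedent. Slow addition of 6 in a hydrocarbon solvent keeps carbene dimerisation and pyrazole formation down, and brief warming completes the Cope shift if the methyl group next to the bond-forming carbon slows it.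

Step 7
Reactants: 11 methyl (3S,3aS)-3-methyl-5-{2-[(triethylsilyl)oxy]propan-2-yl}-1,2,3,3a,4,7-hexahydroazulene-8-carboxylate
Product: 12 [(3S,3aS)-3-methyl-5-{2-[(triethylsilyl)oxy]propan-2-yl}-1,2,3,3a,4,7-hexahydroazulen-8-yl]methanol
Conditions: i-Bu2AlH (2.5 equiv), CH2Cl2, −78 → 0 °C; Rochelle salt work-up
Reagents that add atoms: none
Why: Hydride 1,2-reduction of the conjugated ester stops at the allylic alcohol and does not touch the silyl ether or the isolated alkene.

Step 8
Reactants: 12 [(3S,3aS)-3-methyl-5-{2-[(triethylsilyl)oxy]propan-2-yl}-1,2,3,3a,4,7-hexahydroazulen-8-yl]methanol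
Product: 14 {[2-((3S,3aS)-3,8-dimethyl-1,2,3,3a,4,7-hexahydroazulen-5-yl)propan-2-yl]oxy}triethylsilane, via allylic mesylate 13 (not isolated)
Conditions: Ms2O, Et3N, THF, −20 °C; then LiEt3BH, −20 → 0 °C
Reagents that add atoms: none
Why: Sulfonylation and SN2 displacement by hydride at the unhindered primary allylic carbon turns CH2OH into the C10 methyl group, attack at the fully substituted ring-fusion terminus being disfavoured so that the C1=C10 alkene stays where it is.

Step 9
Reactants: 14 {[2-((3S,3aS)-3,8-dimethyl-1,2,3,3a,4,7-hexahydroazulen-5-yl)propan-2-yl]oxy}triethylsilane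
Product: 16 (3S,3aS,5S,6S)-3,8-dimethyl-5-{2-[(triethylsilyl)oxy]propan-2-yl}-1,2,3,3a,4,5,6,7-octahydroazulen-6-ol, via alkylborane 15 (not isolated)
Conditions: 9-BBN dimer, THF, 60 °C; then NaOH, H2O2, 0 °C → rt
Reagents that add atoms: hydrogen peroxide, OO
Why: Hydroboration–oxidation: 9-BBN does not add to the tetrasubstituted C1=C10 alkene and places boron on the less substituted C8 of the trisubstituted one, syn addition of H and B fixes the side chain on C7 and the oxygen on C8 as trans, approach to the convex face of the tub-shaped cyclohepta-1,4-diene ring (the face of H5) is expected to fix both centres relative to C5, and oxidation proceeds with retention.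

Step 10
Reactants: 17 ferulic acid, (2E)-3-(4-hydroxy-3-methoxyphenyl)prop-2-enoic acid
Product: 19 (2E)-3-{4-[(tert-butyldimethylsilyl)oxy]-3-methoxyphenyl}prop-2-enoic acid, via bis-silyl derivative 18 (not isolated)
Conditions: TBSCl (2.3 equiv), imidazole, DMF, rt; then AcOH, THF/H2O, rt
Reagents that add atoms: tert-butyldimethylsilyl chloride, CC(C)(C)[Si](C)(C)Cl
Why: Silylation of both acidic groups followed by selective hydrolysis of the labile silyl ester leaves the phenol masked as its silyl ether, so that only the carboxylic acid is free for coupling.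

Step 11
Reactants: 16 (3S,3aS,5S,6S)-3,8-dimethyl-5-{2-[(triethylsilyl)oxy]propan-2-yl}-1,2,3,3a,4,5,6,7-octahydroazulen-6-ol; 19 (2E)-3-{4-[(tert-butyldimethylsilyl)oxy]-3-methoxyphenyl}prop-2-enoic acid
Product: 20 (3S,3aS,5S,6S)-3,8-dimethyl-5-{2-[(triethylsilyl)oxy]propan-2-yl}-1,2,3,3a,4,5,6,7-octahydroazulen-6-yl (2E)-3-{4-[(tert-butyldimethylsilyl)oxy]-3-methoxyphenyl}prop-2-enoate
Conditions: EDC·HCl, DMAP, CH2Cl2, rt
Reagents that add atoms: none
Why: Steglich esterification acylates the only free hydroxyl group (the tertiary one is silylated) without touching the stereocentres or the E-alkene of the cinnamate.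

Step 12
Reactants: 20 (3S,3aS,5S,6S)-3,8-dimethyl-5-{2-[(triethylsilyl)oxy]propan-2-yl}-1,2,3,3a,4,5,6,7-octahydroazulen-6-yl (2E)-3-{4-[(tert-butyldimethylsilyl)oxy]-3-methoxyphenyl}prop-2-enoate
Product: 21 (3S,3aS,5S,6S)-5-(2-hydroxypropan-2-yl)-3,8-dimethyl-1,2,3,3a,4,5,6,7-octahydroazulen-6-yl (2E)-3-(4-hydroxy-3-methoxyphenyl)prop-2-enoate (CNP0241038.1)
Conditions: HF·pyridine, pyridine, THF, 0 °C → rt
Reagents that add atoms: none
Why: Buffered fluoride cleaves the aryl tert-butyldimethylsilyl ether and the tertiary triethylsilyl ether in one operation, mildly enough to spare the cinnamate ester, the tertiary alcohol and the tetrasubstituted alkene.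

**Compound list**

1 | 3-methylcyclopent-2-en-1-one | CC1=CC(=O)CC1 | starting material
2 | bis{[(3S)-3-methylcyclopent-1-en-1-yl]oxy}diphenylsilane | O(C1=C[C@@H](C)CC1)[Si](c1ccccc1)(c1ccccc1)OC1=C[C@@H](C)CC1 | intermediate
3 | lithium (3S)-3-methylcyclopent-1-en-1-olate | [Li]OC1=C[C@@H](C)CC1 | intermediate
4 | (3S)-3-methylcyclopent-1-en-1-yl trifluoromethanesulfonate | O=S(=O)(OC1=C[C@@H](C)CC1)C(F)(F)F | intermediate
5 | methyl 2-[(3S)-3-methylcyclopent-1-en-1-yl]acetate | COC(=O)CC1=C[C@@H](C)CC1 | intermediate
6 | methyl 2-diazo-2-[(3S)-3-methylcyclopent-1-en-1-yl]acetate | COC(=O)C(=[N+]=[N-])C1=C[C@@H](C)CC1 | intermediate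
7 | 2-methylbut-3-yn-2-ol | CC(C)(O)C#C | starting material
8 | triethyl[(2-methylbut-3-yn-2-yl)oxy]silane | CC[Si](CC)(CC)OC(C)(C)C#C | intermediate
9 | triethyl[(2-methyl-3-methylidenepent-4-en-2-yl)oxy]silane | CC[Si](CC)(CC)OC(C)(C)C(=C)C=C | intermediate
10 | methyl (1S,2R)-1-[(3S)-3-methylcyclopent-1-en-1-yl]-2-{3-methyl-3-[(triethylsilyl)oxy]but-1-en-2-yl}cyclopropane-1-carboxylate | COC(=O)[C@@]1(C2=C[C@@H](C)CC2)C[C@@H]1C(=C)C(C)(C)O[Si](CC)(CC)CC | intermediate
11 | methyl (3S,3aS)-3-methyl-5-{2-[(triethylsilyl)oxy]propan-2-yl}-1,2,3,3a,4,7-hexahydroazulene-8-carboxylate | COC(=O)C1=C2CC[C@H](C)[C@@H]2CC(C(C)(C)O[Si](CC)(CC)CC)=CC1 | intermediate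
12 | [(3S,3aS)-3-methyl-5-{2-[(triethylsilyl)oxy]propan-2-yl}-1,2,3,3a,4,7-hexahydroazulen-8-yl]methanol | OCC1=C2CC[C@H](C)[C@@H]2CC(C(C)(C)O[Si](CC)(CC)CC)=CC1 | intermediate
13 | [(3S,3aS)-3-methyl-5-{2-[(triethylsilyl)oxy]propan-2-yl}-1,2,3,3a,4,7-hexahydroazulen-8-yl]methyl methanesulfonate | CS(=O)(=O)OCC1=C2CC[C@H](C)[C@@H]2CC(C(C)(C)O[Si](CC)(CC)CC)=CC1 | intermediate
14 | {[2-((3S,3aS)-3,8-dimethyl-1,2,3,3a,4,7-hexahydroazulen-5-yl)propan-2-yl]oxy}triethylsilane | CC1=C2CC[C@H](C)[C@@H]2CC(C(C)(C)O[Si](CC)(CC)CC)=CC1 | intermediate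
15 | 9-[(3S,3aS,5S,6S)-3,8-dimethyl-5-{2-[(triethylsilyl)oxy]propan-2-yl}-1,2,3,3a,4,5,6,7-octahydroazulen-6-yl]-9-borabicyclo[3.3.1]nonane | C1CCC2CCCC1B2[C@H]1CC(C)=C2CC[C@H](C)[C@@H]2C[C@@H]1C(C)(C)O[Si](CC)(CC)CC | intermediate
16 | (3S,3aS,5S,6S)-3,8-dimethyl-5-{2-[(triethylsilyl)oxy]propan-2-yl}-1,2,3,3a,4,5,6,7-octahydroazulen-6-ol | O[C@H]1CC(C)=C2CC[C@H](C)[C@@H]2C[C@@H]1C(C)(C)O[Si](CC)(CC)CC | intermediate
17 | ferulic acid, (2E)-3-(4-hydroxy-3-methoxyphenyl)prop-2-enoic acid | COc1cc(/C=C/C(=O)O)ccc1O | starting material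
18 | tert-butyldimethylsilyl (2E)-3-{4-[(tert-butyldimethylsilyl)oxy]-3-methoxyphenyl}prop-2-enoate | COc1cc(/C=C/C(=O)O[Si](C)(C)C(C)(C)C)ccc1O[Si](C)(C)C(C)(C)C | intermediate
19 | (2E)-3-{4-[(tert-butyldimethylsilyl)oxy]-3-methoxyphenyl}prop-2-enoic acid | COc1cc(/C=C/C(=O)O)ccc1O[Si](C)(C)C(C)(C)C | intermediate
20 | (3S,3aS,5S,6S)-3,8-dimethyl-5-{2-[(triethylsilyl)oxy]propan-2-yl}-1,2,3,3a,4,5,6,7-octahydroazulen-6-yl (2E)-3-{4-[(tert-butyldimethylsilyl)oxy]-3-methoxyphenyl}prop-2-enoate | COc1cc(/C=C/C(=O)O[C@H]2CC(C)=C3CC[C@H](C)[C@@H]3C[C@@H]2C(C)(C)O[Si](CC)(CC)CC)ccc1O[Si](C)(C)C(C)(C)C | intermediate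
21 | (3S,3aS,5S,6S)-5-(2-hydroxypropan-2-yl)-3,8-dimethyl-1,2,3,3a,4,5,6,7-octahydroazulen-6-yl (2E)-3-(4-hydroxy-3-methoxyphenyl)prop-2-enoate | COc1cc(/C=C/C(=O)O[C@H]2CC(C)=C3CC[C@H](C)[C@@H]3C[C@@H]2C(C)(C)O)ccc1O | target

**Step count and risks**

Total step count: 12. Longest linear sequence: 9 steps (1, 2, 3, 6, 7, 8, 9, 11, 12).

Steps most likely to fail, each with one fallback:

Step 6. Two processes may fail. The carbenoid may add to the 1,1-disubstituted alkene of 9 instead of the vinyl group, which after the Cope shift would put the side chain on the wrong ring carbon. The catalyst may also fail to override the resident C4 centre, or the cyclopropane may stereomutate before a slowed Cope shift, giving the C5 epimer. The fallback sets out from 6 and comes back at 11; it takes the side chain out of the diene and builds it afterwards. Buta-1,3-dien-2-ylmagnesium chloride (from chloroprene and Mg) and Me3SiCl give buta-1,3-dien-2-yl(trimethyl)silane F1. Its silyl-bearing alkene is shielded and would have to carry positive charge α to silicon, so the carbenoid should take the free vinyl group. With the appropriate Rh2(DOSP)4 enantiomer, the [4+3] reaction of 6 with F1 should give, through methyl (1S,2S)-1-[(3S)-3-methylcyclopent-1-en-1-yl]-2-[1-(trimethylsilyl)ethenyl]cyclopropane-1-carboxylate F2 (not isolated), the vinylsilane methyl (3S,3aS)-3-methyl-5-(trimethylsilyl)-1,2,3,3a,4,7-hexahydroazulene-8-carboxylate F3. Ipso-iododesilylation (NIS, MeCN/ClCH2CN, 0 °C), for which the conjugated C1=C10 alkene is too electron-poor to compete, gives methyl (3S,3aS)-5-iodo-3-methyl-1,2,3,3a,4,7-hexahydroazulene-8-carboxylate F4. Iodine–lithium exchange (t-BuLi, Et2O, −100 °C) gives methyl (3S,3aS)-5-lithio-3-methyl-1,2,3,3a,4,7-hexahydroazulene-8-carboxylate F5 (not isolated), which is quenched with acetone to methyl (3S,3aS)-5-(2-hydroxypropan-2-yl)-3-methyl-1,2,3,3a,4,7-hexahydroazulene-8-carboxylate F6. Silylation (TESOTf, 2,6-lutidine) returns 11.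

Step 9. The borane may approach the other face of the C7=C8 alkene, giving the alcohol epimeric at both C7 and C8, and addition next to the quaternary carbon may be slow. The fallback sets out from 14 and comes back at 16; it replaces substrate control by reagent control. Hydroboration with monoisopinocampheylborane (the antipode matched to delivery on the face of H5; drawn here for the reagent made from (+)-α-pinene) gives [(3S,3aS,5S,6S)-3,8-dimethyl-5-{2-[(triethylsilyl)oxy]propan-2-yl}-1,2,3,3a,4,5,6,7-octahydroazulen-6-yl](isopinocampheyl)borane F7 (not isolated). Oxidation (NaOH, H2O2) then gives 16. Regiochemistry and syn addition are as in step 9, and this borane also leaves the tetrasubstituted alkene alone.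

Step 8. The allylic mesylate may ionise to an allyl cation, with elimination to a triene or hydride delivery with allylic transposition (exocyclic methylene isomer). The fallback sets out from 12 and comes back at 14; it replaces the sulfonate by a π-allylpalladium intermediate. Acetylation (Ac2O, pyridine, DMAP) gives [(3S,3aS)-3-methyl-5-{2-[(triethylsilyl)oxy]propan-2-yl}-1,2,3,3a,4,7-hexahydroazulen-8-yl]methyl acetate F8. Pd(PPh3)4 with LiEt3BH in THF then delivers hydride to the less hindered primary terminus of the allyl ligand, which leaves the tetrasubstituted alkene in place and gives 14.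

Further compounds
F1 | step 6 | buta-1,3-dien-2-yl(trimethyl)silane | C=CC(=C)[Si](C)(C)C
F2 | step 6 | methyl (1S,2S)-1-[(3S)-3-methylcyclopent-1-en-1-yl]-2-[1-(trimethylsilyl)ethenyl]cyclopropane-1-carboxylate | COC(=O)[C@@]1(C2=C[C@@H](C)CC2)C[C@@H]1C(=C)[Si](C)(C)C
F3 | step 6 | methyl (3S,3aS)-3-methyl-5-(trimethylsilyl)-1,2,3,3a,4,7-hexahydroazulene-8-carboxylate | COC(=O)C1=C2CC[C@H](C)[C@@H]2CC([Si](C)(C)C)=CC1
F4 | step 6 | methyl (3S,3aS)-5-iodo-3-methyl-1,2,3,3a,4,7-hexahydroazulene-8-carboxylate | COC(=O)C1=C2CC[C@H](C)[C@@H]2CC(I)=CC1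
F5 | step 6 | methyl (3S,3aS)-5-lithio-3-methyl-1,2,3,3a,4,7-hexahydroazulene-8-carboxylate | COC(=O)C1=C2CC[C@H](C)[C@@H]2CC([Li])=CC1
F6 | step 6 | methyl (3S,3aS)-5-(2-hydroxypropan-2-yl)-3-methyl-1,2,3,3a,4,7-hexahydroazulene-8-carboxylate | COC(=O)C1=C2CC[C@H](C)[C@@H]2CC(C(C)(C)O)=CC1
F7 | step 9 | [(3S,3aS,5S,6S)-3,8-dimethyl-5-{2-[(triethylsilyl)oxy]propan-2-yl}-1,2,3,3a,4,5,6,7-octahydroazulen-6-yl](isopinocampheyl)borane | C[C@H]1[C@H](B[C@H]3CC(C)=C4CC[C@H](C)[C@@H]4C[C@@H]3C(C)(C)O[Si](CC)(CC)CC)C[C@@H]2C[C@H]1C2(C)C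
F8 | step 8 | [(3S,3aS)-3-methyl-5-{2-[(triethylsilyl)oxy]propan-2-yl}-1,2,3,3a,4,7-hexahydroazulen-8-yl]methyl acetate | CC(=O)OCC1=C2CC[C@H](C)[C@@H]2CC(C(C)(C)O[Si](CC)(CC)CC)=CC1
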